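**Retrosynthetic overview**
1. Ar = 7-methoxy-2-oxo-2H-chromen-8-yl, and each arm is numbered C1 (benzylic), C2, C3, C4 (=CH2), C5 (CH3). The strategy rests on one feature. The ether core Ar–C1H–O–C1′H–Ar is meso-configured (1R,1′S), while the flanking carbinols C2 and C2′ are both R. Each carbinol sits next to an isopropenyl carbon C3(=C4H2), which is the pattern left when a C2–C3 oxirane with a leaving group on C4 is opened reductively.
2. Steps 10–11: both HO–C2/C3=C4 units go back to C2–C3 oxiranes carrying C4–I, and these go back to the bis-2,3-epoxy alcohol 14.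
3. Step 9: all four oxirane C–O bonds come from one double asymmetric epoxidation of the meso bis-(E)-allylic alcohol 13, which is desymmetrised in that step.
4. Steps 5–8: 13 comes from the meso dialdehyde O(CHAr–CHO)2 by Wittig olefination and Luche reduction. The dialdehyde is the C3–C4 glycol-cleavage product of a cis-2,5-diaryltetrahydrofuran-3,4-diol. Its two C–Ar bonds are made by double arylation of 2,5-dimethoxytetrahydrofuran-3,4-diol acetonide with the 8-coumarinylzinc reagent.
5. Ring order: both coumarin bicycles and the oxolane template are bought. The dioxolane is closed in step 4 and opened in step 6, and the oxolane is cleaved in step 7. The two oxiranes are closed together in step 9 and opened together in step 11.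

Key step: step 9

Assumption: 4 is used as the commercial cis/trans mixture and 5 and 6 as anomeric mixtures, because both acetal carbons are planarised on ionisation in step 5.

**Step 1**
Reactants: 1 umbelliferone (7-hydroxycoumarin)
Product: 2 7-hydroxy-8-iodocoumarin
Conditions: I2, KI, aq NH3, 0 °C → rt; acidic work-up
Reagents that add atoms: iodine, II
Why: Electrophilic aromatic iodination of the phenoxide should go to C8, the ortho position of highest electron density in umbelliferone (the site also taken in Duff and Mannich reactions), and it creates no stereocentre.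

**Step 2**
Reactants: 2 7-hydroxy-8-iodocoumarin
Product: 3 8-iodo-7-methoxycoumarin
Conditions: MeI, K2CO3, acetone, reflux
Reagents that add atoms: iodomethane, CI
Why: Williamson ether synthesis on the acidic 7-OH, with the lactone and the aryl iodide inert to carbonate in acetone.

**Step 3**
Reactants: 4 2,5-dimethoxy-2,5-dihydrofuran
Product: 5 2,5-dimethoxytetrahydrofuran-3,4-diol (3,4-cis, anomeric mixture)
Conditions: OsO4 (cat.), NMO, acetone/H2O, rt
Reagents that add atoms: N-methylmorpholine N-oxide, C[N+]1([O-])CCOCC1 (oxygen relayed through osmium); water, O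
Why: Upjohn dihydroxylation adds both oxygens to one face of the ring alkene, so C3 and C4 become a cis-diol, and the mixed configuration of the acetal carbons is of no consequence.

**Step 4**
Reactants: 5 2,5-dimethoxytetrahydrofuran-3,4-diol
Product: 6 3,4-O-isopropylidene-2,5-dimethoxytetrahydrofuran (cis-fused, anomeric mixture)
Conditions: Me2C(OMe)2, PPTS (cat.), CH2Cl2, rt
Reagents that add atoms: 2,2-dimethoxypropane, COC(C)(C)OC
Why: Acid-catalysed transketalisation closes the dioxolane on the cis-diol and gives a cis-fused bicyclo[3.3.0] system whose concave face is blocked for the next step.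

**Step 5**
Reactants: 3 8-iodo-7-methoxycoumarin (two equivalents are incorporated); 6 3,4-O-isopropylidene-2,5-dimethoxytetrahydrofuran
Product: 8 meso 2,5-cis-diaryl tetrahydrofuran acetonide (both Ar groups trans to the dioxolane; 2R,3R,4S,5S), via arylzinc iodide 7 (not isolated)
Conditions: 3 (2.6 equiv), Zn dust, LiCl, THF, 50 °C; THF exchanged for toluene/CH2Cl2; 6, BF3·OEt2 (promoter), −40 °C → rt
Reagents that add atoms: none
Why: LiCl-mediated zinc insertion into the C8–I bond tolerates the lactone, and the arylzinc then replaces both methoxy groups in turn through BF3-generated furanosyl oxocarbenium ions (C-glycosylation-type arylation), each time entering on the convex face anti to the dioxolane, which sets C2 and C5 (later C1 and C1′) cis to each other and makes 8 meso.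

**Step 6**
Reactants: 8 meso diaryl tetrahydrofuran acetonide
Product: 9 meso (2R,3S,4R,5S)-2,5-bis(7-methoxy-2-oxo-2H-chromen-8-yl)tetrahydrofuran-3,4-diol
Conditions: AcOH/H2O 4:1, 50 °C
Reagents that add atoms: none
Why: Acid-catalysed ketal hydrolysis frees the cis-diol under conditions too mild to ionise the benzylic ring C–O bonds, which are deactivated by the neighbouring oxygenated carbons, so C2 and C5 keep their configuration.

**Step 7**
Reactants: 9 meso diaryl tetrahydrofuran-3,4-diol; 10 2-(triphenylphosphoranylidene)propanal
Product: 12 meso bis-(E)-enal O[CH(Ar)CH=C(CH3)CHO]2 (1R,1′S), via meso dialdehyde 11 (not isolated)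
Conditions: NaIO4 on silica gel, CH2Cl2, rt; filter; 10 (3 equiv), CH2Cl2, rt → 40 °C
Reagents that add atoms: 2-(triphenylphosphoranylidene)propanal (10), CC(C=O)=P(c1ccccc1)(c1ccccc1)c1ccccc1
Why: Malaprade glycol cleavage breaks C3–C4 of the template ring and the neutral filtrate is olefinated at once in a Wittig reaction with the stabilised ylide, which should give both (E)-2-methylenals (the geometry that later fixes C2) without base and so without enolisation of the α-aryl-α-alkoxy aldehyde centres.

**Step 8**
Reactants: 12 meso bis-(E)-enal
Product: 13 meso bis-(E)-allylic alcohol O[CH(Ar)CH=C(CH3)CH2OH]2 (1R,1′S)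
Conditions: NaBH4, CeCl3·7H2O, MeOH/THF, −40 °C
Reagents that add atoms: none
Why: Luche reduction attacks the enal carbonyls in the 1,2 sense much faster than borohydride touches the coumarin lactones or their conjugated C3=C4 bonds, and it creates no stereocentre.

**Step 9**
Reactants: 13 meso bis-(E)-allylic alcohol
Product: 14 bis-epoxy alcohol; each arm is a [(2S,3S)-3-substituted-2-methyloxiran-2-yl]methanol, with benzylic carbons 1R and 1′S
Conditions: Ti(OiPr)4 (0.5 equiv), L-(+)-DIPT (0.6 equiv), anhydrous TBHP in decane (5 equiv), 4 Å MS, CH2Cl2, −20 °C; aq tartaric acid work-up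
Reagents that add atoms: tert-butyl hydroperoxide, CC(C)(C)OO
Why: Each primary hydroxyl and a tert-butylperoxy ligand exchange onto one titanium of the dimeric titanium–tartrate complex, and the bound alkene attacks the coordinated peroxide oxygen along the O–O axis, so the transfer is intramolecular and the C2–O and C3–O bonds of an arm form in one suprafacial event. The closest known reaction is the Katsuki–Sharpless asymmetric epoxidation run in two directions on achiral or meso bis-allylic alcohols. Each of the two oxiranes is thus closed by a concerted [2+1] oxygen-atom transfer that carries the E geometry over into a trans relation between C1 and the CH2OH carbon. C2, C3, C2′ and C3′ are all fixed by the L-(+)-tartrate ligand, which converts (E)-2-methyl allylic alcohols into (2S,3S)-epoxy alcohols, while C1 and C1′ are spectators. The step needs the same absolute facial sense in two mirror-image arms, that is reagent control over the A(1,3)-biased C1 centre in the mismatched arm, and this is supported by the substrate class (primary carbinol, E-trisubstituted, hydrogen cis to CH2OH), for which the tartrate bias is strongest; a single facial error gives an achiral meso diastereomer that chromatography can remove and only a double error gives the enantiomer, so enantiomeric purity is amplified statistically. Chemoselectivity rests on the coumarin C3=C4 bonds being electron-poor and having no hydroxyl to bind titanium.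

**Step 10**
Reactants: 14 bis-epoxy alcohol
Product: 15 bis-epoxy iodide (same spatial arrangement; oxirane carbons now designated 2R,3S in each arm because CH2I outranks the ring CH)
Conditions: I2, PPh3, imidazole, CH2Cl2, 0 °C
Reagents that add atoms: iodine, II
Why: Appel-type iodination activates only the two primary hydroxyls and replaces them by SN2 attack of iodide at C4 and C4′, with the imidazole buffer protecting the oxiranes, so no stereocentre is touched.

**Step 11**
Reactants: 15 bis-epoxy iodide
Product: 16 target CNP0283712.1, 8-[(1R,2R)-2-hydroxy-1-{[(1S,2R)-2-hydroxy-1-(7-methoxy-2-oxo-2H-chromen-8-yl)-3-methylbut-3-en-1-yl]oxy}-3-methylbut-3-en-1-yl]-7-methoxy-2H-chromen-2-one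
Conditions: activated Zn dust, AcOH (4 equiv), EtOH, 0 °C → rt
Reagents that add atoms: none
Why: Zinc inserts into each C4–I bond and the organozinc expels the oxirane oxygen from C3 (reductive β-elimination of a 2,3-epoxy iodide), which forms the C3=C4H2 methylene and leaves the C2–O bond intact, so both carbinols keep the geometry set in step 9 and are now designated R because C1 outranks the sp2 carbon C3.

**Compound list**
1 | umbelliferone | O=c1ccc2ccc(O)cc2o1 | starting material
2 | 7-hydroxy-8-iodocoumarin | O=c1ccc2ccc(O)c(I)c2o1 | intermediate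
3 | 8-iodo-7-methoxycoumarin | COc1ccc2ccc(=O)oc2c1I | intermediate
4 | 2,5-dimethoxy-2,5-dihydrofuran (cis/trans mixture) | COC1C=CC(OC)O1 | starting material
5 | 2,5-dimethoxytetrahydrofuran-3,4-diol (3,4-cis) | COC1OC(OC)[C@H](O)[C@@H]1O | intermediate
6 | 3,4-O-isopropylidene-2,5-dimethoxytetrahydrofuran | COC1OC(OC)[C@@H]2OC(C)(C)O[C@H]12 | intermediate
7 | (7-methoxy-2-oxo-2H-chromen-8-yl)zinc iodide (LiCl complex) | COc1ccc2ccc(=O)oc2c1[Zn]I | intermediate
8 | meso 2,5-cis-diaryl-3,4-O-isopropylidenetetrahydrofuran | COc1ccc2ccc(=O)oc2c1[C@H]1O[C@@H](c2c(OC)ccc3ccc(=O)oc23)[C@@H]2OC(C)(C)O[C@H]12 | intermediate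
9 | meso 2,5-cis-diaryltetrahydrofuran-3,4-diol | COc1ccc2ccc(=O)oc2c1[C@H]1O[C@@H](c2c(OC)ccc3ccc(=O)oc23)[C@H](O)[C@@H]1O | intermediate
10 | 2-(triphenylphosphoranylidene)propanal | CC(C=O)=P(c1ccccc1)(c1ccccc1)c1ccccc1 | starting material
11 | meso dialdehyde O(CHAr–CHO)2 | O=C[C@@H](c1c(OC)ccc2ccc(=O)oc12)O[C@@H](c1c(OC)ccc2ccc(=O)oc12)C=O | intermediate
12 | meso bis-(E)-enal | O=C/C(C)=C/[C@H](O[C@@H](c1c(OC)ccc2ccc(=O)oc12)/C=C(\C)C=O)c1c(OC)ccc2ccc(=O)oc12 | intermediate
13 | meso bis-(E)-allylic alcohol | OC/C(C)=C/[C@H](O[C@@H](c1c(OC)ccc2ccc(=O)oc12)/C=C(\C)CO)c1c(OC)ccc2ccc(=O)oc12 | intermediate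
14 | bis-(2S,3S)-epoxy alcohol | OC[C@]1(C)O[C@H]1[C@H](O[C@@H](c1c(OC)ccc2ccc(=O)oc12)[C@@H]1O[C@@]1(C)CO)c1c(OC)ccc2ccc(=O)oc12 | intermediate
15 | bis-epoxy iodide | IC[C@]1(C)O[C@H]1[C@H](O[C@@H](c1c(OC)ccc2ccc(=O)oc12)[C@@H]1O[C@@]1(C)CI)c1c(OC)ccc2ccc(=O)oc12 | intermediate
16 | CNP0283712.1 | C=C(C)[C@@H](O)[C@H](O[C@@H](c1c(OC)ccc2ccc(=O)oc12)[C@H](O)C(=C)C)c1c(OC)ccc2ccc(=O)oc12 | target

**Total step count:** 11. **Longest linear sequence:** 9 steps (4 → 16 through steps 3–11, or 1 → 16 through steps 1, 2 and 5–11).

**Steps most likely to fail**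

Step 9 (key step).
- Risk: in the mismatched arm the conformation imposed by allylic strain at C1 may erode or override the facial bias of the tartrate. That arm may also react so slowly that opening of the first oxirane by titanium alkoxides competes.
- Fallback: undirected reagent control by a chiral dioxirane.
  - Setting out from 13, both hydroxyls are silylated (TBSCl, imidazole, DMF) to give the bis-TBS ether of 13 F1.
  - F1 is submitted to a Shi epoxidation with the enantiomer of the fructose-derived ketone (made from L-sorbose). The conditions are Oxone, K2CO3–AcOH buffer near pH 9, MeCN/dimethoxymethane/water, 0 °C.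
  - This should give the bis-(S,S)-epoxide bis-TBS ether F2 through a spiro transition state that reads only the trisubstituted alkene and needs no bound hydroxyl.
  - HF·pyridine in THF then removes the silyl groups, and the route is rejoined at 14.

Step 5.
- Risk: the doubly ortho-substituted, lactone-bearing arylzinc may be too weak a nucleophile. The oxocarbenium ion could then lose a proton and drift towards furan formation, or the second substitution could stall or lose its facial selectivity.
- Fallback: introduce a more electron-rich aryl group and build the pyranone rings afterwards.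
  - Setting out from 6, commercial 2-iodo-1,3-dimethoxybenzene is converted (Zn, LiCl, THF) into 2,6-dimethoxyphenylzinc iodide F3.
  - Under the BF3·OEt2 conditions F3 should give the meso bis(2,6-dimethoxyphenyl)tetrahydrofuran acetonide F4.
  - Double Vilsmeier–Haack formylation (POCl3, DMF), para to one methoxy group of each ring, gives the bis(3-formyl-2,6-dimethoxyphenyl) compound F5.
  - MgI2·OEt2 cleaves only the methoxy group chelated to each formyl group and gives the bis-salicylaldehyde F6.
  - Wittig olefination with ethyl (triphenylphosphoranylidene)acetate in refluxing N,N-diethylaniline gives the bis(2-hydroxycinnamate) F7. F7 isomerises and lactonises in the same flask, and the route is rejoined at 8.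

Step 7.
- Risk: slow olefination by the weakly nucleophilic formyl ylide leaves the dialdehyde exposed to hydration and to enolisation, which would lose the meso relation at C1/C1′. The enal product may also be homologated a second time.
- Fallback: a two-stage homologation through a thioester.
  - Setting out from 9, the diol is cleaved as before to 11.
  - The filtrate is treated with the more nucleophilic S-ethyl 2-(triphenylphosphoranylidene)propanethioate in CH2Cl2 at 0 °C → rt. This gives the bis-(E)-enethioate F8, which cannot react further with the ylide.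
  - Fukuyama reduction (Et3SiH, Pd/C, acetone, rt) should then turn both thioesters into aldehydes without touching the lactones, and the route is rejoined at 12.

**Further compounds**
F1 | step 9 | bis-TBS ether of 13 | CC(C)(C)[Si](C)(C)OC/C(C)=C/[C@H](O[C@@H](c1c(OC)ccc2ccc(=O)oc12)/C=C(\C)CO[Si](C)(C)C(C)(C)C)c1c(OC)ccc2ccc(=O)oc12
F2 | step 9 | bis-(S,S)-epoxide bis-TBS ether | CC(C)(C)[Si](C)(C)OC[C@]1(C)O[C@H]1[C@H](O[C@@H](c1c(OC)ccc2ccc(=O)oc12)[C@@H]1O[C@@]1(C)CO[Si](C)(C)C(C)(C)C)c1c(OC)ccc2ccc(=O)oc12
F3 | step 5 | 2,6-dimethoxyphenylzinc iodide | COc1cccc(OC)c1[Zn]I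
F4 | step 5 | meso bis(2,6-dimethoxyphenyl)tetrahydrofuran acetonide | COc1cccc(OC)c1[C@H]1O[C@@H](c2c(OC)cccc2OC)[C@@H]2OC(C)(C)O[C@H]12
F5 | step 5 | bis(3-formyl-2,6-dimethoxyphenyl) compound | COc1ccc(C=O)c(OC)c1[C@H]1O[C@@H](c2c(OC)ccc(C=O)c2OC)[C@@H]2OC(C)(C)O[C@H]12
F6 | step 5 | bis-salicylaldehyde | COc1ccc(C=O)c(O)c1[C@H]1O[C@@H](c2c(OC)ccc(C=O)c2O)[C@@H]2OC(C)(C)O[C@H]12
F7 | step 5 | bis(2-hydroxycinnamate) | COc1ccc(/C=C/C(=O)OCC)c(O)c1[C@H]1O[C@@H](c2c(OC)ccc(/C=C/C(=O)OCC)c2O)[C@@H]2OC(C)(C)O[C@H]12
F8 | step 7 | bis-(E)-enethioate | CCSC(=O)/C(C)=C/[C@H](O[C@@H](c1c(OC)ccc2ccc(=O)oc12)/C=C(\C)C(=O)SCC)c1c(OC)ccc2ccc(=O)oc12
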